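**Retrosynthetic overview**
1. Target 15 comes from LiAlH4 reduction of the diester 14, which gives both the C3 CH2OH and the C5 3-hydroxypropyl chain.
2. The trans-2-aryl-3-carbomethoxy-dihydrobenzofuran 14 is formed last, by a proposed isothiourea-catalysed lactone ring-opening / 5-endo oxa-Michael / protonation cascade of the 3-arylidene-coumaranone 13.
3. 13 comes from a Knoevenagel condensation of coumaranone 12 (made in 3 steps from dihydroferulic acid and glyoxylic acid) with aryl aldehyde 7.
4. The erythro 8-O-4′ diol unit in 7 (C7/C8) comes from a proline-catalysed anti-aldol of the aryloxyacetaldehyde 4 (from syringaldehyde) with veratraldehyde, followed by chemoselective reduction.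
5. Ring order: all three benzene rings pre-exist. The lactone ring forms in step 6, and the dihydrobenzofuran ring forms in step 9.

**Assumptions (one line):** the SMILES encodes a trans-(2R,3S) dihydrobenzofuran and an erythro-(7S,8R) side chain. The catalyst enantiomers (L-proline, and the isothiourea enantiomer) are assigned from stereochemical models and would be confirmed by a quick screen.

**Compounds in order of first appearance**
- 1 syringaldehyde
- 2 bromoacetaldehyde diethyl acetal
- 3 4-(2,2-diethoxyethoxy)-3,5-dimethoxybenzaldehyde
- 4 2-(4-formyl-2,6-dimethoxyphenoxy)acetaldehyde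
- 5 veratraldehyde
- 6 (2S,3S)-3-(3,4-dimethoxyphenyl)-3-hydroxy-2-(4-formyl-2,6-dimethoxyphenoxy)propanal
- 7 (1S,2R)-1-(3,4-dimethoxyphenyl)-2-(4-formyl-2,6-dimethoxyphenoxy)propane-1,3-diol
- 8 dihydroferulic acid
- 9 glyoxylic acid
- 10 racemic 2-hydroxy-2-[2-hydroxy-3-methoxy-5-(2-carboxyethyl)phenyl]acetic acid
- 11 methyl 3-(3-hydroxy-7-methoxy-2-oxo-2,3-dihydrobenzofuran-5-yl)propanoate (racemic)
- 12 methyl 3-(7-methoxy-2-oxo-2,3-dihydrobenzofuran-5-yl)propanoate
- 13 (E)-3-arylidene coumaranone carrying the diol side chain
- 14 trans-(2R,3R) diester (the descriptor at C3 changes from S to R because CO2Me outranks C2)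
- 15 target

**Step 1**
Reactants: 1 syringaldehyde; 2 bromoacetaldehyde diethyl acetal
Product: 3
Conditions: K2CO3, KI (cat.), DMF, 110 °C
Reagents that add atoms: bromoacetaldehyde diethyl acetal, CCOC(CBr)OCC
Why: Williamson O-alkylation of the acidic phenol puts the aryl ether on and masks the aliphatic aldehyde; the aryl CHO survives.

**Step 2**
Reactants: 3
Product: 4
Conditions: 2 M HCl, THF/H2O (1:1), 50 °C; crude product used at once
Reagents that add atoms: water, O
Why: acetal hydrolysis releases the aryloxyacetaldehyde (present as its hydrate); the aryl aldehyde is unaffected.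

**Step 3**
Reactants: 4; 5 veratraldehyde
Product: 6
Conditions: L-proline (30 mol%), DMF, 4 °C; 4 added by syringe pump over 16 h to 5 (4 equiv)
Reagents that add atoms: veratraldehyde, COc1ccc(C=O)cc1OC
Why: proline-enamine cross-aldol (MacMillan-type α-oxyaldehyde aldol). The s-trans enamine attacks the Re face of veratraldehyde with carboxylic-acid direction (Houk–List model), giving the anti (= erythro) adduct with C7 = S and C8 = S. Slow addition suppresses donor self-aldol, and the enamine forms on the aliphatic aldehyde only. This is the first stereocentre step.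

**Step 4**
Reactants: 6
Product: 7
Conditions: NaBH4 (0.3 equiv), CH2Cl2/MeOH (4:1), −78 °C, 30 min
Reagents that add atoms: none
Why: the α-aryloxy aliphatic aldehyde is far more electrophilic than the electron-rich aryl aldehyde, so only it is reduced; after reduction C8 can no longer epimerise.

**Step 5**
Reactants: 8 dihydroferulic acid; 9 glyoxylic acid
Product: 10
Conditions: NaOH (3 equiv), H2O, 50 °C, 24 h; then HCl to pH 1
Reagents that add atoms: glyoxylic acid, O=CC(=O)O
Why: phenoxide hydroxyalkylation (Lederer–Manasse type) at the only free ortho position, since the para position is blocked and the other ortho position carries OMe.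

**Step 6**
Reactants: 10
Product: 11
Conditions: MeOH, H2SO4 (cat.), reflux; then toluene, TsOH (cat.), Dean–Stark
Reagents that add atoms: methanol, CO
Why: Fischer esterification of the chain acid; the o-hydroxymandelic acid lactonises to the 3-hydroxycoumaranone.

**Step 7**
Reactants: 11
Product: 12
Conditions: H2 (1 atm), 10% Pd/C, AcOH, HClO4 (cat.), 50 °C
Reagents that add atoms: none
Why: hydrogenolysis of the benzylic α-hydroxy carbonyl; the lactone and ester survive and the racemic C3 centre is removed.

**Step 8**
Reactants: 7; 12
Product: 13
Conditions: piperidine (0.2 equiv), AcOH (0.2 equiv), toluene, 80 °C, 4 Å MS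
Reagents that add atoms: none
Why: Knoevenagel condensation at the acidic C3–H of the coumaranone; the free hydroxyls are tolerated, and the E/Z geometry is immaterial because the alkene is consumed in step 9.

**Step 9**
Reactants: 13
Product: 14
Conditions: (2S,3R)-HyperBTM (10 mol%), MeOH (20 equiv), CH2Cl2 (0.05 M), 40 °C, 48 h
Reagents that add atoms: methanol, CO
Why: Proposed new method: the isothiourea acylates through the activated aryl-ester lactone, opening it to a phenoxide-tethered α-aryl-cinnamoyl ammonium. The phenoxide then adds 5-endo to the β-carbon (C2), with face selection by the chiral ammonium ion pair. The ammonium enolate is protonated at C3 syn to the new C2 aryl (trans), and MeOH releases the methyl ester and the catalyst. Any ring-opened hydroxy ester simply relactonises, so the trans dihydrobenzofuran ester is the thermodynamic sink. The closest known reactions are isothiourea aryl-ester oxa-Michael/lactonisation cascades and base-mediated 5-endo oxa-Michael closures to 2-aryl-dihydrobenzofuran-3-esters.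

**Step 10**
Reactants: 14
Product: 15 target
Conditions: LiAlH4 (5 equiv), THF, 0 °C to rt, 2 h; Rochelle salt work-up
Reagents that add atoms: none
Why: hydride reduction converts both methyl esters to primary alcohols. The aryl ethers, the benzylic ether and the free OH groups are untouched, and the four stereocentres are not affected.

**Compound list**
1 | syringaldehyde | COc1cc(C=O)cc(OC)c1O | starting material
2 | bromoacetaldehyde diethyl acetal | CCOC(CBr)OCC | starting material
3 | 4-(2,2-diethoxyethoxy)-3,5-dimethoxybenzaldehyde | CCOC(COc1c(OC)cc(C=O)cc1OC)OCC | intermediate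
4 | 2-(4-formyl-2,6-dimethoxyphenoxy)acetaldehyde | O=CCOc1c(OC)cc(C=O)cc1OC | intermediate
5 | veratraldehyde | COc1ccc(C=O)cc1OC | starting material
6 | erythro aldol aldehyde, (2S,3S) | COc1ccc([C@H](O)[C@@H](C=O)Oc2c(OC)cc(C=O)cc2OC)cc1OC | intermediate
7 | erythro diol aryl aldehyde, (1S,2R) | COc1ccc([C@H](O)[C@@H](CO)Oc2c(OC)cc(C=O)cc2OC)cc1OC | intermediate
8 | dihydroferulic acid | COc1cc(CCC(=O)O)ccc1O | starting material
9 | glyoxylic acid | O=CC(=O)O | starting material
10 | o-hydroxymandelic acid (racemic) | OC(C(=O)O)c1cc(CCC(=O)O)cc(OC)c1O | intermediate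
11 | 3-hydroxycoumaranone methyl ester (racemic) | COC(=O)CCc1cc2C(O)C(=O)Oc2c(OC)c1 | intermediate
12 | coumaranone methyl ester | COC(=O)CCc1cc2CC(=O)Oc2c(OC)c1 | intermediate
13 | (E)-3-arylidene coumaranone | COc1ccc([C@H](O)[C@@H](CO)Oc2c(OC)cc(/C=C3/C(=O)Oc4c(OC)cc(CCC(=O)OC)cc43)cc2OC)cc1OC | intermediate
14 | trans diester | COc1ccc([C@H](O)[C@@H](CO)Oc2c(OC)cc([C@@H]3Oc4c(OC)cc(CCC(=O)OC)cc4[C@H]3C(=O)OC)cc2OC)cc1OC | intermediate
15 | target | COc1ccc([C@H](O)[C@@H](CO)Oc2c(OC)cc([C@@H]3Oc4c(OC)cc(CCCO)cc4[C@H]3CO)cc2OC)cc1OC | target

**Totals:** 10 steps in total; longest linear sequence 7 steps (1→2→3→4→8→9→10).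

**Three steps most likely to fail**
1. **Step 9 (the proposed new step).** The 5-endo oxa-Michael onto an electron-rich β-aryl acyl ammonium may be slow, and methanolysis and relactonisation may compete, eroding ee. Fallback (known chemistry, different approach): build the 2-aryl-benzofuran-3-carboxylate (salicylaldehyde + ethyl diazoacetate/HBF4, then Pd C2-arylation). Hydrogenate it with a chiral Ru–NHC catalyst to the cis-2,3-dihydrobenzofuran, then epimerise C3 to trans with DBU, and reduce with LiAlH4.
2. **Step 3.** Veratraldehyde is a poor acceptor, and donor self-aldol or dehydration may compete. Fallback: O-alkylate the phenol from syringaldehyde with 2-bromo-1-(3,4-dimethoxyphenyl)ethanone and hydroxymethylate with HCHO/K2CO3. Then set 7S,8R by Ru–TsDPEN dynamic-kinetic-resolution transfer hydrogenation (HCO2H/Et3N).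
3. **Step 5.** Ortho-hydroxyalkylation may be low-yielding or unselective with this para-blocked phenol. Fallback: Casnati–Skattebøl ortho-formylation (MgCl2/Et3N/(CH2O)n) of methyl dihydroferulate. Then homologate with Ph3P=CHOMe and HCl, oxidise (Pinnick) and lactonise to give 12.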